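**Plan**
The retrosynthesis cuts O1–C2 and C3–C4 of the pyran ring in one operation (retro-hetero-Diels–Alder), giving an o-quinone methide of ring A and 3,4,5-trimethoxystyrene.
Enabling feature: O1 is the phenolic oxygen of ring A and C4 is a benzylic CH2 ortho to it, so O1–C8a–C4a–C4 is a latent o-quinone methide heterodiene; the 7-OMe para to C4a eases its formation.
C2–C3, with the trimethoxyphenyl group on C2, is the matching electron-rich styrene 2π partner.
Forward: rings A and B are bought as two aldehydes; a Wittig methylenation gives the styrene, a borohydride reduction gives the o-hydroxybenzyl alcohol, and the pyran ring is closed last by [4+2] union of the two halves.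
Stereochemistry: C2, the only stereocentre, is set in the cycloaddition by a chiral Brønsted acid that holds the o-quinone methide as a hydrogen-bonded ion pair; no later step touches it.

Key step: step 3

Remark: the sense of induction cannot be predicted for this substrate; the first run shows which enantiomer of the catalyst favours 2S, and step 3 is written for it.

Step 1
Reactants: 1 3,4,5-trimethoxybenzaldehyde
Product: 2 3,4,5-trimethoxystyrene (5-ethenyl-1,2,3-trimethoxybenzene)
Conditions: Ph3PCH3Br, KOtBu, THF, 0 °C to rt
Reagents that add atoms: methyltriphenylphosphonium bromide, C[P+](c1ccccc1)(c1ccccc1)c1ccccc1.[Br-]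
Why: Wittig methylenation of a non-enolisable aryl aldehyde with the unstabilised ylide should give the terminal styrene; no stereocentre is formed.

Step 2
Reactants: 3 2-hydroxy-3,4-dimethoxybenzaldehyde
Product: 4 6-(hydroxymethyl)-2,3-dimethoxyphenol (2-hydroxy-3,4-dimethoxybenzyl alcohol)
Conditions: NaBH4, MeOH, 0 °C; pH 7 buffer work-up, used fresh
Reagents that add atoms: none
Why: Borohydride reduction of an aryl aldehyde to the benzylic alcohol leaves the phenol and methyl ethers untouched, and a cold neutral work-up avoids premature loss of water from this electron-rich o-hydroxybenzyl alcohol; no stereocentre is formed.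

Step 3
Reactants: 4 6-(hydroxymethyl)-2,3-dimethoxyphenol; 2 3,4,5-trimethoxystyrene
Product: 6 (2S)-7,8,3',4',5'-pentamethoxyflavan, via o-quinone methide 5 (not isolated)
Conditions: 3,3'-bis(2,4,6-triisopropylphenyl)-H8-BINOL N-triflylphosphoramide (5 mol %, whichever enantiomer delivers the 2S flavan), 2 (3 equiv), 5 Å MS, PhMe, –20 to 0 °C, slow addition of 4; Et3N quench
Reagents that add atoms: none
Why: Proposed new method: the chiral acid protonates the benzylic hydroxyl of 4, which leaves as water with help from the para-methoxy and ortho-hydroxy groups to give o-quinone methide 5, hydrogen-bonded through its carbonyl oxygen to the chiral phosphoramide anion; the CH2 terminus of styrene 2 then adds to the exocyclic methylene carbon while the carbonyl oxygen closes onto the benzylic carbon of the styrene in a concerted but asynchronous inverse-electron-demand hetero-Diels–Alder reaction. The closest known reaction type is the chiral N-triflylphosphoramide-catalysed [4+2] cycloaddition of styrenes with o-quinone methides generated from o-hydroxybenzhydryl alcohols; new here is a methide carbon without a substituent, so that C2 is the only stereocentre and no C4 aryl group helps to orient the diene in the catalyst pocket. The dihydropyran ring closes by intermolecular [4+2] cycloaddition (the four atoms O=C–C=CH2 of 5 plus the two vinyl carbons of 2), forming C3–C4 and O1–C2 together. The C2 configuration should be controlled by the catalyst alone: the bound anion shields one face of 5 and the 3,3'-aryl walls fix the endo/exo orientation of the trimethoxyphenyl group. Regioselectivity (aryl on the carbon next to oxygen) follows from the polarisation of the partners, the nucleophilic CH2 of the styrene meeting the electrophilic methide carbon. Self-condensation of 5 is suppressed by slow addition of 4 into excess 2, and the stereocentre is kept by a cold Et3N quench before the acid can re-ionise the benzylic C2–O bond.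

**Compound list**
1 | 3,4,5-trimethoxybenzaldehyde | COc1cc(C=O)cc(OC)c1OC | starting material
2 | 3,4,5-trimethoxystyrene (5-ethenyl-1,2,3-trimethoxybenzene) | COc1cc(C=C)cc(OC)c1OC | intermediate
3 | 2-hydroxy-3,4-dimethoxybenzaldehyde | COc1ccc(C=O)c(O)c1OC | starting material
4 | 6-(hydroxymethyl)-2,3-dimethoxyphenol | COc1ccc(CO)c(O)c1OC | intermediate
5 | 2,3-dimethoxy-6-methylidenecyclohexa-2,4-dien-1-one (o-quinone methide) | COC1=C(OC)C(=O)C(=C)C=C1 | intermediate
6 | (2S)-7,8,3',4',5'-pentamethoxyflavan [(2S)-7,8-dimethoxy-2-(3,4,5-trimethoxyphenyl)chromane] | COc1cc([C@@H]2CCc3ccc(OC)c(OC)c3O2)cc(OC)c1OC | target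

**Totals**
Total step count: 3. Longest linear sequence: 2 steps (1 → 2 → 6 or 3 → 4 → 6).

**Steps most likely to fail**

Step 3 (carries the label). The chiral anion may not tell apart the two faces of the small, C4-unsubstituted o-quinone methide, giving poor facial selectivity. The methide may also self-condense or alkylate an electron-rich ring faster than it is trapped, and the acid may re-open the benzylic C2–O bond and erode the stereocentre. The fallback uses known chemistry throughout, sets out from 3 and comes back at 6. Claisen–Schmidt condensation of 3 with commercial 3',4',5'-trimethoxyacetophenone (KOH, EtOH, rt) should give the chalcone (E)-3-(2-hydroxy-3,4-dimethoxyphenyl)-1-(3,4,5-trimethoxyphenyl)prop-2-en-1-one F1. Hydrogenation of the C=C bond only (H2, Pd/C, EtOAc, stopped after one equivalent) should give the dihydrochalcone 3-(2-hydroxy-3,4-dimethoxyphenyl)-1-(3,4,5-trimethoxyphenyl)propan-1-one F2. Noyori asymmetric transfer hydrogenation (RuCl[(R,R)-TsDPEN](p-cymene), HCO2H/Et3N) should give, by analogy with acetophenone, the carbinol (1R)-3-(2-hydroxy-3,4-dimethoxyphenyl)-1-(3,4,5-trimethoxyphenyl)propan-1-ol F3. Intramolecular Mitsunobu etherification (PPh3, DIAD, THF, 0 °C) then closes the same pyran ring at O1–C2 with inversion, turning the R carbinol into the 2S flavan 6.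

Step 2. The electron-rich o-hydroxybenzyl alcohol may lose water during work-up or storage and oligomerise through the o-quinone methide before it reaches the key step. The fallback sets out from 3 and comes back at intermediate 5. After the NaBH4 reduction is run in EtOH, the ethanolic solution is made weakly acidic (Amberlyst-15, rt) without isolating the diol, so that the solvent traps the transient methide. This should give the storable, chromatographable benzylic ether 6-(ethoxymethyl)-2,3-dimethoxyphenol F5. Under the acid of step 3, F5 should lose ethanol (taken up by the sieves) and deliver 5.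

Step 1. The electron-rich styrene may oligomerise on heating or on acidic silica while it is being freed from triphenylphosphine oxide, and residual phosphine oxide could bind the acid catalyst of step 3. The fallback sets out from 1 and comes back at 2 by Peterson olefination. Addition of Me3SiCH2MgCl (THF, 0 °C) should give the racemic β-hydroxysilane 1-(3,4,5-trimethoxyphenyl)-2-(trimethylsilyl)ethanol F4. Syn-elimination with KH (THF, rt) should then give 2 with only volatile silicon by-products.

**Further compounds**
F1 | step 3 | (E)-3-(2-hydroxy-3,4-dimethoxyphenyl)-1-(3,4,5-trimethoxyphenyl)prop-2-en-1-one | COc1cc(C(=O)/C=C/c2ccc(OC)c(OC)c2O)cc(OC)c1OC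
F2 | step 3 | 3-(2-hydroxy-3,4-dimethoxyphenyl)-1-(3,4,5-trimethoxyphenyl)propan-1-one | COc1cc(C(=O)CCc2ccc(OC)c(OC)c2O)cc(OC)c1OC
F3 | step 3 | (1R)-3-(2-hydroxy-3,4-dimethoxyphenyl)-1-(3,4,5-trimethoxyphenyl)propan-1-ol | COc1cc([C@H](O)CCc2ccc(OC)c(OC)c2O)cc(OC)c1OC
F4 | step 1 | 1-(3,4,5-trimethoxyphenyl)-2-(trimethylsilyl)ethanol (racemic) | COc1cc(C(O)C[Si](C)(C)C)cc(OC)c1OC
F5 | step 2 | 6-(ethoxymethyl)-2,3-dimethoxyphenol | CCOCc1ccc(OC)c(OC)c1O
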